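The data come from a simulation for an exercise; noise was put on by code.

Each closed, stirred flask here holds a fixed stock of nucleophile, and the blue run can show what one target costs from that stock.

| flask | electrophile | nucleophile | remark | time |
|---|---|---|---|---|
| blue | 0.055 M | 0.0525 M | run made earlier |  |
| epsilon | 0.050 M | 0.0400 M |  | 12 min |
| eta | 0.030 M | 0.0800 M |  | 12 min |
| alpha | 0.030 M | 0.0200 M |  | 12 min |
| delta | 0.20 M | 0.0120 M |  | 12 min |
| theta | 0.050 M | 0.0525 M |  | 12 min |

blue run (percent of the electrophile charged)

| time / min | target / % | electrophile / % |
|---|---|---|
| 0.500 | 9.3 | 92.6 |
| 1.33 | 19.0 | 80.8 |
| 2.50 | 25.3 | 77.3 |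
| 4.00 | 30.5 | 69.1 |

(scatter of a reading: 1 percentage point)

- the numbers in the tables scatter with a standard deviation of 1 percentage point

1. the flasks by amount of target, in percent of the electrophile charged, highest first, at 12 min (epsilon / eta / alpha / delta / theta)
2. the amount of target, in percent of the electrophile charged of the flask you put first, at 12 min
3. the amount of target, in percent of the electrophile charged of the flask you put last, at 12 min

I read the first blue point as a starting rate on the charged nucleophile and get a rate constant k of 3.54 M⁻¹ min⁻¹, a rough reading, since it counts the nucleophile as whole although some of it has been used by then. Between the last two readings the target is still rising, and with k and the electrophile then standing, that slope asks for a free nucleophile of only 0.0134 M. So I define the nucleophile cost n, the nucleophile gone per target formed, and read it from the midpoint of those readings as 2.55, a reading that carries the scatter. Nucleophile therefore disappears faster than target appears.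

With n held constant, the nucleophile charge divided by n is then my estimate of where the target stops. In percent of the electrophile charged, it is 41.2% for theta, 31.4% for epsilon, 26.1% for alpha and 2.35% for delta, while eta stands at 105%. That gives my order, eta more than theta, theta more than epsilon, epsilon more than alpha and alpha more than delta.

In delta, nucleophile is the limiting reagent, and with the electrophile in excess I take its early loss as pseudo-first-order, at n nucleophile per target, which gives an estimated half-life of 0.384 min, far shorter than 12 min. So I commit to that estimate for delta, 2.35%. In eta the electrophile and the nucleophile divided by n stand nearly level, so simple second order with constant kn gives 76.5%.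

The forecast reads eta > theta > epsilon > alpha > delta, with 51% and 4.6%, on the ground “every flask should be near equilibrium”. The order is the same as mine, but both numbers differ from mine.

The flasks give eta > theta > epsilon > alpha > delta, with 67.7% and 3.21%. In eta, the self-condensation product stands at 0.0154 M, holding 0.0308 M of nucleophile against 0.0203 M in target. My weak link was a constant n: eta's own cost comes to 3.52, above the blue 2.55.

    2 nucleophile → self-condensation product (k = 1.50 M⁻¹ min⁻¹)
    nucleophile + acid set free ⇌ protonated nucleophile, settled at all times (K = 1.30 × 10⁵ M⁻¹)
    electrophile + nucleophile → acid set free + target (k = 3.90 M⁻¹ min⁻¹)
    crystals ⇌ acid set free, rate k4*(cs4 - [acid set free]) while solid is left; crystals form when [acid set free] > cs4 (solubility = 32.0 mM, k = 10.0 min⁻¹)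

In delta's neighbour with 0.048 M of nucleophile, the blue cost gives an estimate of 9.41%. That flask gives 11.9%, a cost of 2.01.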